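**Retrosynthetic overview**

1. The strategy rests on ring A: C5, C6, C7 and C8 carry four adjacent oxygens, with O5 and O8 para. This is a hydroquinone whose four oxygenated carbons can come from one squarate unit fused onto the C4a=C8a bond of the pyranone (ring C).
2. Endgame: target ⇐ its 7-O-allyl ether ⇐ (8-O-methylation) 7-allyloxy-5,8-dihydroxy-6-methoxyflavone. Key disconnection: the C8–C8a bond and ring A, by thermal ring expansion of a 4-hydroxy-4-(4-pyranon-3-yl)cyclobutenone.
3. The cyclobutenone ⇐ 5-magnesiated 2-aryl-4-pyranone + symmetric diallyl squarate. O6 and O7 are told apart only afterwards: on the adduct just the C3 allyloxy group is a vinylogous ester, so it alone is removed by palladium, and the resulting symmetric vinylogous acid is methylated.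
4. The 5-iodo-2-aryl-4-pyranone ⇐ 3-iodo-4-methoxybut-3-en-2-one + 3,4,5-trimethoxybenzoyl chloride, so the iodine is in place before ring C exists and no regioselective halogenation of the pyranone is needed.
5. Ring order: ring B is bought, ring C is made in steps 2–3, ring A is closed last in step 8.

Key step: step 8

Assumption: diallyl squarate is made from squaric acid and two equivalents of allyl alcohol (step 4) rather than bought; all chiral intermediates are racemic and the target has no stereocentre.

**Route**

Step 1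
Reactants: 1 (E)-4-methoxybut-3-en-2-one
Product: 2 (Z)-3-iodo-4-methoxybut-3-en-2-one
Conditions: NIS (1.05 equiv), CH2Cl2, 0 °C to rt, dark
Reagents that add atoms: N-iodosuccinimide, O=C1CCC(=O)N1I
Why: Electrophilic α-iodination of a β-alkoxy enone takes place at C3, its only nucleophilic carbon, and loss of the C3 proton restores the enone, so the future C5 iodine of the pyranone is fixed here (the alkene geometry is of no consequence because C4 later reacts by addition–elimination).

Step 2
Reactants: 2 (Z)-3-iodo-4-methoxybut-3-en-2-one; 3 3,4,5-trimethoxybenzoyl chloride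
Product: 4 (Z)-4-iodo-5-methoxy-1-(3,4,5-trimethoxyphenyl)pent-4-ene-1,3-dione (mainly enolised)
Conditions: 2 (2.0 equiv), LiN(SiMe3)2 (2.0 equiv), THF, −78 °C; then 3 (1.0 equiv), −78 to −30 °C; aq. NH4Cl
Reagents that add atoms: none
Why: Crossed Claisen-type C-acylation of the kinetic lithium enolate of the methyl ketone by the aroyl chloride should give the 1,3-diketone, the second equivalent of enolate serving as base for the acidic product while the vinyl iodide is inert to the amide base at −78 °C.

Step 3
Reactants: 4 (Z)-4-iodo-5-methoxy-1-(3,4,5-trimethoxyphenyl)pent-4-ene-1,3-dione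
Product: 5 5-iodo-2-(3,4,5-trimethoxyphenyl)-4H-pyran-4-one
Conditions: CF3CO2H, CH2Cl2, rt
Reagents that add atoms: none
Why: Acid-promoted 6-endo oxa-Michael addition of the enol oxygen to the β-methoxy enone followed by loss of methanol (addition–elimination cyclisation) should close the 4-pyranone with iodine on C5 and hydrogen on C6.

Step 4
Reactants: 6 squaric acid (3,4-dihydroxycyclobut-3-ene-1,2-dione); 7 allyl alcohol (prop-2-en-1-ol; two equivalents are built into the product)
Product: 8 diallyl squarate (3,4-bis(allyloxy)cyclobut-3-ene-1,2-dione)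
Conditions: allyl alcohol (excess, 2 equiv consumed), toluene, reflux, Dean–Stark trap
Reagents that add atoms: allyl alcohol (second equivalent of 7), C=CCO
Why: Twofold Fischer-type esterification of the strongly acidic, self-catalysing vinylogous diacid, each hydroxyl being replaced by one allyloxy group with loss of one water, is driven to the diester by azeotropic removal of water and is the standard way to dialkyl squarates.

Step 5
Reactants: 5 5-iodo-2-(3,4,5-trimethoxyphenyl)-4H-pyran-4-one; 8 diallyl squarate
Product: 10 2,3-bis(allyloxy)-4-hydroxy-4-[4-oxo-6-(3,4,5-trimethoxyphenyl)-4H-pyran-3-yl]cyclobut-2-en-1-one (racemic), via pyranonylmagnesium chloride 9 (not isolated)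
Conditions: iPrMgCl·LiCl (1.05 equiv), THF, −40 °C; then cannulated into 8 (1.2 equiv), THF, −78 to −20 °C; aq. NH4Cl
Reagents that add atoms: none
Why: Iodine–magnesium exchange of an α-iodo-β-alkoxy enone is fast at −40 °C, and the alkenylmagnesium should add 1,2 (Grignard addition) to one of the two equivalent strained carbonyls of the symmetric squarate, so no regiochemical question arises and the new carbinol centre, formed as a racemate, is erased in step 8.

Step 6
Reactants: 10 2,3-bis(allyloxy)-4-hydroxy-4-[4-oxo-6-(3,4,5-trimethoxyphenyl)-4H-pyran-3-yl]cyclobut-2-en-1-one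
Product: 11 2-(allyloxy)-3,4-dihydroxy-4-[4-oxo-6-(3,4,5-trimethoxyphenyl)-4H-pyran-3-yl]cyclobut-2-en-1-one (racemic; enol of a symmetric 1,3-dione)
Conditions: Pd(PPh3)4 (5 mol %), sodium p-toluenesulfinate (1.05 equiv), THF–MeOH, 0 °C; cold 1 M HCl, EtOAc extraction; used at once
Reagents that add atoms: none
Why: Tsuji–Trost deallylation with zerovalent palladium should ionise only the allyl group on C3, whose leaving group is the delocalised 1,3-diketonate (a vinylogous carboxylate), whereas the C2 allyl enol ether would have to release a far more basic enolate and, after the first cleavage, a dianion; the sulfinate traps the allyl fragment as a sulfone.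

Step 7
Reactants: 11 2-(allyloxy)-3,4-dihydroxy-4-[4-oxo-6-(3,4,5-trimethoxyphenyl)-4H-pyran-3-yl]cyclobut-2-en-1-one
Product: 12 2-(allyloxy)-4-hydroxy-3-methoxy-4-[4-oxo-6-(3,4,5-trimethoxyphenyl)-4H-pyran-3-yl]cyclobut-2-en-1-one (racemic)
Conditions: Me3SiCHN2 (1.1 equiv), toluene–MeOH 4:1, 0 °C; AcOH quench
Reagents that add atoms: (trimethylsilyl)diazomethane, C[Si](C)(C)C=[N+]=[N-]
Why: Diazoalkane O-methylation (esterification type) of the strongly acidic vinylogous acid is fast and, because the two oxygens of the 1,3-dione enol are related by the mirror plane through C2 and C4, methylation of either gives the same 3-methoxy-2-allyloxy cyclobutenone while the tertiary alcohol stays free.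

Step 8
Reactants: 12 2-(allyloxy)-4-hydroxy-3-methoxy-4-[4-oxo-6-(3,4,5-trimethoxyphenyl)-4H-pyran-3-yl]cyclobut-2-en-1-one
Product: 15 7-(allyloxy)-5,8-dihydroxy-6-methoxy-2-(3,4,5-trimethoxyphenyl)-4H-chromen-4-one, via (Z)-dienylketene 13 (not isolated), via 8aH-chromene-4,8-dione 14 (not isolated)
Conditions: toluene (0.01 M, degassed), 110 °C, argon
Reagents that add atoms: none
Why: Heating should cleave the C1–C4 bond of the cyclobutenone in a conrotatory 4π electrocyclic opening in which the donor hydroxyl turns outward, so that the pyranonyl group ends up cis to the ketene in dienylketene 13. The ketene C=C, the former ring alkene and the pyranone C=C bond that carries the substituent (C5=C6 in the numbering of 5) then make up a hexatriene that closes by thermal disrotatory 6π electrocyclisation, joining the ketene carbon (future C8) to the pyranone CH next to the ring oxygen (future C8a) and closing the six-membered ring A as dienone 14, which enolises to hydroquinone 15. The closest known reaction is the Moore rearrangement of 4-aryl-, 4-heteroaryl- and 4-alkenyl-4-hydroxycyclobutenones derived from squarate esters. No stereocentre remains, since the carbinol carbon becomes the sp2 carbon C5 and the transient C8a–H centre of 14 is lost on aromatisation. The step needs outward rotation of the hydroxyl, which the known torquoselectivity of donor groups provides, and closure at C8a, which is the only possibility because the other neighbour of the attachment carbon is the C4 carbonyl carbon. The cyclobutenone delivers C5–C8 with methoxy on C6 and allyloxy on C7 already in place, and dilute, air-free toluene at 110 °C should keep the allyl enol ether below the onset of a Claisen shift and protect the hydroquinone from oxidation.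

Step 9
Reactants: 15 7-(allyloxy)-5,8-dihydroxy-6-methoxy-2-(3,4,5-trimethoxyphenyl)-4H-chromen-4-one
Product: 16 7-(allyloxy)-5-hydroxy-6,8-dimethoxy-2-(3,4,5-trimethoxyphenyl)-4H-chromen-4-one
Conditions: MeI (1.2 equiv), K2CO3 (1.5 equiv), acetone, rt, argon
Reagents that add atoms: iodomethane, CI
Why: Williamson methylation with a weak base should alkylate only the free 8-hydroxyl, because the 5-hydroxyl is tied up in a hydrogen bond to the C4 carbonyl and is not alkylated under these mild conditions, while exclusion of air prevents oxidation to the 5,8-quinone.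

Step 10
Reactants: 16 7-(allyloxy)-5-hydroxy-6,8-dimethoxy-2-(3,4,5-trimethoxyphenyl)-4H-chromen-4-one
Product: 17 5,7-dihydroxy-6,8,3',4',5'-pentamethoxyflavone (target)
Conditions: Pd(PPh3)4 (5 mol %), morpholine (3 equiv), THF, rt
Reagents that add atoms: none
Why: Tsuji–Trost deallylation of the aryl allyl ether with zerovalent palladium and morpholine as allyl acceptor should free the acidic 7-hydroxyl under neutral conditions that leave all five methyl ethers untouched.

**Compound list**

1 | (E)-4-methoxybut-3-en-2-one | CO/C=C/C(C)=O | starting material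
2 | (Z)-3-iodo-4-methoxybut-3-en-2-one | CO/C=C(\I)C(C)=O | intermediate
3 | 3,4,5-trimethoxybenzoyl chloride | COc1cc(C(Cl)=O)cc(OC)c1OC | starting material
4 | (Z)-4-iodo-5-methoxy-1-(3,4,5-trimethoxyphenyl)pent-4-ene-1,3-dione | COc1cc(cc(OC)c1OC)C(=O)CC(=O)C(/I)=C/OC | intermediate
5 | 5-iodo-2-(3,4,5-trimethoxyphenyl)-4H-pyran-4-one | COc1cc(-c2cc(=O)c(I)co2)cc(OC)c1OC | intermediate
6 | squaric acid (3,4-dihydroxycyclobut-3-ene-1,2-dione) | OC1=C(O)C(=O)C1=O | starting material
7 | allyl alcohol (prop-2-en-1-ol) | C=CCO | starting material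
8 | diallyl squarate (3,4-bis(allyloxy)cyclobut-3-ene-1,2-dione) | C=CCOC1=C(OCC=C)C(=O)C1=O | intermediate
9 | [4-oxo-6-(3,4,5-trimethoxyphenyl)-4H-pyran-3-yl]magnesium chloride (LiCl complex) | COc1cc(-c2cc(=O)c([Mg]Cl)co2)cc(OC)c1OC | intermediate
10 | 2,3-bis(allyloxy)-4-hydroxy-4-[4-oxo-6-(3,4,5-trimethoxyphenyl)-4H-pyran-3-yl]cyclobut-2-en-1-one (racemic) | O=C1C(OCC=C)=C(OCC=C)C1(O)c1coc(-c2cc(OC)c(OC)c(OC)c2)cc1=O | intermediate
11 | 2-(allyloxy)-3,4-dihydroxy-4-[4-oxo-6-(3,4,5-trimethoxyphenyl)-4H-pyran-3-yl]cyclobut-2-en-1-one (racemic) | O=C1C(OCC=C)=C(O)C1(O)c1coc(-c2cc(OC)c(OC)c(OC)c2)cc1=O | intermediate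
12 | 2-(allyloxy)-4-hydroxy-3-methoxy-4-[4-oxo-6-(3,4,5-trimethoxyphenyl)-4H-pyran-3-yl]cyclobut-2-en-1-one (racemic) | O=C1C(OCC=C)=C(OC)C1(O)c1coc(-c2cc(OC)c(OC)c(OC)c2)cc1=O | intermediate
13 | (3Z)-2-(allyloxy)-4-hydroxy-3-methoxy-4-[4-oxo-6-(3,4,5-trimethoxyphenyl)-4H-pyran-3-yl]buta-1,3-dien-1-one (dienylketene) | C=CCOC(=C=O)/C(OC)=C(/O)c1coc(-c2cc(OC)c(OC)c(OC)c2)cc1=O | intermediate
14 | 7-(allyloxy)-5-hydroxy-6-methoxy-2-(3,4,5-trimethoxyphenyl)-8aH-chromene-4,8-dione (racemic) | O=C1C(OCC=C)=C(OC)C(O)=C2C(=O)C=C(c3cc(OC)c(OC)c(OC)c3)OC12 | intermediate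
15 | 7-(allyloxy)-5,8-dihydroxy-6-methoxy-2-(3,4,5-trimethoxyphenyl)-4H-chromen-4-one | C=CCOc1c(OC)c(O)c2c(=O)cc(-c3cc(OC)c(OC)c(OC)c3)oc2c1O | intermediate
16 | 7-(allyloxy)-5-hydroxy-6,8-dimethoxy-2-(3,4,5-trimethoxyphenyl)-4H-chromen-4-one | C=CCOc1c(OC)c(O)c2c(=O)cc(-c3cc(OC)c(OC)c(OC)c3)oc2c1OC | intermediate
17 | 5,7-dihydroxy-6,8,3',4',5'-pentamethoxyflavone | COc1cc(-c2cc(=O)c3c(O)c(OC)c(O)c(OC)c3o2)cc(OC)c1OC | target

**Step count and risks**

Total step count: 10. Longest linear sequence: 9 steps (1, 2, 3, 5, 6, 7, 8, 9, 10); step 4 is a one-step side branch.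

Steps most likely to fail:

- **Step 8 (key step).** The dienylketene may fail to close onto the acceptor-substituted pyranone alkene fast enough. It could then revert and reopen with the hydroxyl turned inward, so that the free hydroxyl captures the ketene as a butenolide, or it could oligomerise. Fallback: the route leaves from 12, whose tertiary alcohol is silylated (Me3SiCl, Et3N, DMAP cat., CH2Cl2) to 2-(allyloxy)-3-methoxy-4-[4-oxo-6-(3,4,5-trimethoxyphenyl)-4H-pyran-3-yl]-4-(trimethylsilyloxy)cyclobut-2-en-1-one F1. With no hydroxyl left to trap the ketene, thermolysis in toluene should give only the ring-expanded mono-protected hydroquinone 7-(allyloxy)-8-hydroxy-6-methoxy-2-(3,4,5-trimethoxyphenyl)-5-(trimethylsilyloxy)-4H-chromen-4-one F2. Its silyl ether is cleaved with K2CO3 in MeOH under argon, and the route is rejoined at 15.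

- **Step 6.** Palladium ionisation could be followed by recombination of the allyl fragment at carbon, or the vinylogous acid 11 could suffer ring cleavage before it is methylated. Fallback: the differentiation is moved to the stable squarate stage. Starting from 8, saponification with one equivalent of NaOH (THF–water, then HCl) gives 3-(allyloxy)-4-hydroxycyclobut-3-ene-1,2-dione F3, and Me3SiCHN2 in toluene–MeOH converts it to 3-(allyloxy)-4-methoxycyclobut-3-ene-1,2-dione F4. The magnesium reagent 9, made from 5 as in step 5, is added to F4. This should give 12 together with its regioisomer 3-(allyloxy)-4-hydroxy-2-methoxy-4-[4-oxo-6-(3,4,5-trimethoxyphenyl)-4H-pyran-3-yl]cyclobut-2-en-1-one F5, which has to be removed by chromatography, at the cost of material since the two carbonyls of F4 differ little. The route is rejoined at 12.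

- **Step 2.** The iodinated enolate may undergo O-acylation, self-condensation or loss of iodine. Fallback: the halogen is introduced after ring C is made. Starting from 1 and 3, the same enolate acylation without iodine gives (E)-5-methoxy-1-(3,4,5-trimethoxyphenyl)pent-4-ene-1,3-dione F6, and CF3CO2H closes it to 2-(3,4,5-trimethoxyphenyl)-4H-pyran-4-one F7. Iodination with NIS (CF3CO2H cat., MeCN) should give 5, which must be separated from the isomer 3-iodo-2-(3,4,5-trimethoxyphenyl)-4H-pyran-4-one F8 and from any ring-B iodinated material. The route is rejoined at 5.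

**Further compounds**

F1 | step 8 | 2-(allyloxy)-3-methoxy-4-[4-oxo-6-(3,4,5-trimethoxyphenyl)-4H-pyran-3-yl]-4-(trimethylsilyloxy)cyclobut-2-en-1-one | O=C1C(OCC=C)=C(OC)C1(O[Si](C)(C)C)c1coc(-c2cc(OC)c(OC)c(OC)c2)cc1=O
F2 | step 8 | 7-(allyloxy)-8-hydroxy-6-methoxy-2-(3,4,5-trimethoxyphenyl)-5-(trimethylsilyloxy)-4H-chromen-4-one | C=CCOc1c(OC)c(O[Si](C)(C)C)c2c(=O)cc(-c3cc(OC)c(OC)c(OC)c3)oc2c1O
F3 | step 6 | 3-(allyloxy)-4-hydroxycyclobut-3-ene-1,2-dione | C=CCOC1=C(O)C(=O)C1=O
F4 | step 6 | 3-(allyloxy)-4-methoxycyclobut-3-ene-1,2-dione | C=CCOC1=C(OC)C(=O)C1=O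
F5 | step 6 | 3-(allyloxy)-4-hydroxy-2-methoxy-4-[4-oxo-6-(3,4,5-trimethoxyphenyl)-4H-pyran-3-yl]cyclobut-2-en-1-one | O=C1C(OC)=C(OCC=C)C1(O)c1coc(-c2cc(OC)c(OC)c(OC)c2)cc1=O
F6 | step 2 | (E)-5-methoxy-1-(3,4,5-trimethoxyphenyl)pent-4-ene-1,3-dione | COc1cc(cc(OC)c1OC)C(=O)CC(=O)/C=C/OC
F7 | step 2 | 2-(3,4,5-trimethoxyphenyl)-4H-pyran-4-one | COc1cc(-c2cc(=O)cco2)cc(OC)c1OC
F8 | step 2 | 3-iodo-2-(3,4,5-trimethoxyphenyl)-4H-pyran-4-one | COc1cc(-c2occc(=O)c2I)cc(OC)c1OC
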